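in all of them: Q 0.20 M
- summer: J 0.66 equiv; run made earlier
- noon: J 1.9 equiv; run made earlier
- winter: J 3.1 equiv; run made earlier
- eta: J 0.900 equiv; time 1.0 h
- gamma: J 1.80 equiv; time 1.0 h
- theta: J 3.60 equiv; time 1.0 h

| run | time / min | D / % | L / % | E / % | Q / % |
|---|---|---|---|---|---|
| summer | 3.00 | 16 | 0 | 6 | 85 |
| summer | 8.00 | 18 | 5 | 8 | 71 |
| summer | 20.0 | 22 | 6 | 11 | 57 |
| summer | 40.0 | 21 | 15 | 14 | 53 |
| noon | 3.00 | 28 | 0 | 9 | 59 |
| noon | 8.00 | 44 | 3 | 18 | 34 |
| noon | 20.0 | 45 | 7 | 22 | 24 |
| noon | 40.0 | 41 | 15 | 25 | 19 |
| winter | 10.0 | 56 | 6 | 24 | 20 |
| winter | 20.0 | 56 | 3 | 28 | 15 |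
| winter | 30.0 | 50 | 9 | 31 | 14 |
| winter | 40.0 | 52 | 11 | 33 | 11 |

(readings scatter by 1.5 percentage points)

- which of these there is most of at the end, counted by the Q in it, eta (E / L / D / Q)
- which of these there is most of at the end, counted by the Q in it, gamma (E / L / D / Q)
- which of these there is most of at the end, counted by the Q in it, theta (E / L / D / Q)
- final amount of the leader among these, as a percentage of the Q charged, in eta
- final amount of the leader among these, as a percentage of the Q charged, in gamma
- final amount of the leader among these, as a percentage of the Q charged, in theta

- percent here means Q units held: one L counts as two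

- After 1.0 h of stirring at constant temperature, D must stand ahead of Q. So we must decide how much J to charge in the next run.
- The noon run loses 5 percentage points of Q over its last 20.0 min, yet J remains. So we treat Q + J ⇌ D as near balance.
- J is the limiting reagent in eta, so we write its balance. Each D and each E holds one J. Each L holds one J but counts as two Q, so L enters at 0.5. What the charge minus these leaves we call outside J.
- We form the stall quotient: Q times outside J, divided by D, all as fractions of the Q charged.
- The last readings give 0.593 in summer, 0.540 at noon and 0.464 in winter. We carry their mean as a reading, 0.532.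
- Where Q equals D, outside J must equal the stall quotient.
- With Q equal to D, the Q balance makes D plus 0.5 L equal to 0.5 of the Q charged minus 0.5 E, so L cancels. The J charge needed, per Q charged, is 0.5 + stall quotient + 0.5 × E.
- With E from the last noon reading, 25 %, this gives 1.16 equivalents of J. That is the crossing charge, the charge of J at which Q and D stand level.
- Eta lies below it, so we expect Q over D there. Gamma and theta lie above it, so we expect D over Q. Our rule says nothing of E.
- The forecast names Q at 34 % in eta, D at 36 % in gamma and D at 43 % in theta. Its ground: “Q stalls even when J is left over”.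
- We would charge above the crossing charge.

The flasks give Q at 37.3 % in eta, D at 35.8 % in gamma and D at 45.3 % in theta.

    Q + J ⇌ D (K = 11.3 /M, k = 0.382 /M/min)
    Q + J ⇌ E (K = 13.2 /M, k = 0.129 /M/min)
    J ⇌ G (K = 0.380, k = 0.0194 /min)
    Q + D → L (k = 0.0685 /M/min)

The flasks put the crossing at 1.19 equiv, beside our 1.16 equivalents, and eta lies below it. Theta shows what the charge does to Q, though D leads there. Q ends at 9.02 % in theta and at 37.3 % with the difference in equivalents of J taken away, and that difference is the main reason. A further flask with 1.40 equiv of J lies above our crossing charge, and there D holds 31.5 % against 24.1 % of Q.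

(The numbers in the tables stem from a simulated flask for substances that don't exist, and the scatter is random.)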